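**Plan**
1. Labels: C1–C15 along the chain (C1 = alkyne CH); the ring O joins C7 and C12. The oxepane core (O, C7–C12) is C2-symmetric about the axis through O and the midpoint of C9–C10: C7 and C12 are both R and each sits next to a ring CH2, so the ring is a C7–O–C12 bis-nucleophile plus a C8–C11 cis-butene bis-electrophile.
2. Retrosynthetic cuts: silyl groups; C3=C4 (enyne cross-metathesis); C6–Cl, C9–Cl, C13–Br (from alcohols, inversion); C5–C6 (allylation); C13–C14 (ethylation); last, C7–C8 and C11–C12 together.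
3. Forward: diglycolyl bis-imide + (Z)-1,4-diiodobut-2-ene give the trans-oxepene, the only ring of the skeleton (step 3). Dihydroxylation/lactonisation then breaks the symmetry (temporary γ-lactone C6(=O)–O–C9); the C13 arm is built first, then the lactone is opened and the C6 arm built.
4. Stereochemistry: C7/C12 from two (S)-benzyloxazolidinones; C9/C10 from syn-dihydroxylation of homotopic alkene faces, then inversion at C9 (Cl); C13 from catalyst-controlled Et2Zn addition, then inversion (Br); C6 from Brown allylboration, then inversion (Cl); Z-C3=C4 from enyne cross-metathesis.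
5. Helpers removed: auxiliaries (steps 4, 6), lactone (step 10), TBS and TIPS (step 17).

Key step: step 3

Remark: (Z)-1,4-diiodobut-2-ene is assumed to keep its Z geometry when made and used cold in the dark; "top face" below means the ring face that carries the C6 arm.

Step 1
Reactants: 1 (S)-4-benzyl-1,3-oxazolidin-2-one; 2 diglycolyl chloride (2,2'-oxydiacetyl dichloride)
Product: 3 3,3'-(2,2'-oxydiacetyl)bis[(4S)-4-benzyl-1,3-oxazolidin-2-one]
Conditions: 1 (2.05 equiv), n-BuLi, THF, −78 °C; then 2, −78 → 0 °C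
Reagents that add atoms: none
Why: N-acylation of the lithiated oxazolidinone by the bis-acid chloride is the standard entry to N-acyl oxazolidinones and creates no stereocentre.

Step 2
Reactants: 4 (Z)-1,4-dichlorobut-2-ene
Product: 5 (Z)-1,4-diiodobut-2-ene
Conditions: NaI, acetone, 0 °C → rt, dark; filtered and used at once
Reagents that add atoms: sodium iodide [Na+].[I-]
Why: Finkelstein exchange (SN2 at both primary allylic carbons, driven by precipitation of NaCl) should give the more reactive bis-electrophile without touching the Z double bond.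

Step 3
Reactants: 3 bis-imide; 5 (Z)-1,4-diiodobut-2-ene
Product: 7 3,3'-{[(2R,7R)-2,3,6,7-tetrahydrooxepine-2,7-diyl]dicarbonyl}bis[(4S)-4-benzyl-1,3-oxazolidin-2-one], via mono-alkylated allylic iodide 6 (not isolated)
Conditions: NaHMDS (2.2 equiv), THF, −78 °C; then 5 (1.0 equiv) added slowly, high dilution, −78 → −45 °C
Reagents that add atoms: none
Why: Proposed new method: double deprotonation of 3 should give the bis-(Z)-sodium enolate; C-alkylation by one allylic iodide terminus of 5 gives 6, and the remaining enolate then displaces the second allylic iodide intramolecularly, so the C7–O–C12 bis-nucleophile and the cis-butenediyl bis-electrophile are joined in a formal (4+3) annulation that forms C7–C8 and C11–C12. The closest known reaction types are the Evans-type alkylation of N-glycolyl oxazolidinone sodium enolates with allylic iodides and the intramolecular alkylation of α-alkoxy amide enolates by (Z)-allylic halides to 2,7-disubstituted oxepenes. The ring closes in the 7-exo-tet mode, the cis double bond of 5 holding the electrophilic carbon within reach of the enolate and becoming C9=C10. C7 and C12 are each set by an (S)-benzyloxazolidinone, the chelated Z-enolate being alkylated on the face away from the benzyl group, which gives R at both carbons and hence the trans, C2-symmetric ring. The step needs SN2 closure over SN2' closure (5-exo attack at C9 would give a vinyl tetrahydrofuran), cyclisation over oligomerisation, and an intact Z geometry; these should be secured by the primary iodide leaving groups, slow addition of 5 to dilute bis-enolate at low temperature, the fact that only a Z-configured intermediate can close, and both auxiliaries directing to the same trans product.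

Step 4
Reactants: 7 C2-symmetric oxepene bis-imide
Product: 9 γ-lactone (C2 carbonyl to O-4) of (2R,4R,5S,7R)-7-{[(4S)-4-benzyl-2-oxo-1,3-oxazolidin-3-yl]carbonyl}-4,5-dihydroxyoxepane-2-carboxylic acid, via cis-diol 8 (not isolated)
Conditions: OsO4 (cat.), NMO, acetone/H2O, rt; then Et3N, DMAP (cat.), CH2Cl2, rt
Reagents that add atoms: osmium tetroxide O=[Os](=O)(=O)=O (catalytic oxygen carrier) and N-methylmorpholine N-oxide C[N+]1([O-])CCOCC1 (stoichiometric oxygen source)
Why: Upjohn syn-dihydroxylation of the ring alkene, whose two faces are homotopic in C2-symmetric 7 so that one cis-diol results, followed by acyl transfer from the imide to the only hydroxyl that is 1,3-cis to an acyl group (O–C9, five-membered lactone), sets C9 and C10 and tells apart both the two arms and the two oxygens.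

Step 5
Reactants: 9 hydroxy lactone imide
Product: 10 5-O-tert-butyldimethylsilyl ether of 9
Conditions: TBSOTf, 2,6-lutidine, CH2Cl2, −78 → 0 °C
Reagents that add atoms: tert-butyldimethylsilyl trifluoromethanesulfonate CC(C)(C)[Si](C)(C)OS(=O)(=O)C(F)(F)F
Why: Silylation of the only free hydroxyl with a silyl triflate and a hindered base is routine and masks O–C10, the oxygen kept in the target, so that O–C9 alone can later become chloride.

Step 6
Reactants: 10 silyl ether lactone imide
Product: 11 γ-lactone (C2 carbonyl to O-4) of (2R,4R,5S,7R)-5-[(tert-butyldimethylsilyl)oxy]-4-hydroxy-7-(hydroxymethyl)oxepane-2-carboxylic acid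
Conditions: NaBH4, THF/H2O, 0 °C
Reagents that add atoms: none
Why: Aqueous borohydride reduces the activated N-acyl oxazolidinone to the primary alcohol (reductive removal of an Evans auxiliary) much faster than it attacks a lactone, which frees the C13 arm and returns the second auxiliary.

Step 7
Reactants: 11 primary alcohol
Product: 12 γ-lactone (C2 carbonyl to O-4) of (2R,4R,5S,7R)-5-[(tert-butyldimethylsilyl)oxy]-7-formyl-4-hydroxyoxepane-2-carboxylic acid
Conditions: Dess–Martin periodinane, CH2Cl2, 0 °C → rt; used at once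
Reagents that add atoms: none
Why: Dess–Martin oxidation under neutral conditions should give the α-alkoxy aldehyde without epimerising C12.

Step 8
Reactants: 12 aldehyde
Product: 13 γ-lactone (C2 carbonyl to O-4) of (2R,4R,5S,7R)-5-[(tert-butyldimethylsilyl)oxy]-4-hydroxy-7-[(1S)-1-hydroxypropyl]oxepane-2-carboxylic acid
Conditions: Et2Zn, Ti(OiPr)4, (1R,2R)-1,2-bis(trifluoromethanesulfonamido)cyclohexane (cat.), toluene, −20 °C; aq NH4Cl
Reagents that add atoms: diethylzinc CC[Zn]CC
Why: Titanium/bis-sulfonamide-catalysed addition of diethylzinc is reagent-controlled, the (1R,2R)-ligand directing ethyl to the Si face, which is also the Felkin–Anh (non-chelate) face of this α-alkoxy aldehyde, so (13S) should result while the lactone stays inert to the zinc reagent.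

Step 9
Reactants: 13 secondary alcohol
Product: 14 γ-lactone (C2 carbonyl to O-4) of (2R,4R,5S,7R)-7-[(1R)-1-bromopropyl]-5-[(tert-butyldimethylsilyl)oxy]-4-hydroxyoxepane-2-carboxylic acid
Conditions: CBr4, P(n-Oct)3, toluene, 70 °C
Reagents that add atoms: carbon tetrabromide BrC(Br)(Br)Br
Why: Appel bromination via the alkoxyphosphonium ion is an SN2 process, so (13S)-OH should give the (13R)-bromide of the target with inversion.

Step 10
Reactants: 14 bromo lactone
Product: 15 (2R,4R,5S,7R)-7-[(1R)-1-bromopropyl]-5-[(tert-butyldimethylsilyl)oxy]-4-hydroxy-N-methoxy-N-methyloxepane-2-carboxamide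
Conditions: MeNH(OMe)·HCl, AlMe3, CH2Cl2, 0 °C → rt
Reagents that add atoms: N,O-dimethylhydroxylamine hydrochloride CNOC.Cl
Why: Aluminium-amide aminolysis of the lactone (Weinreb amide formation) cleaves the temporary ring, leaving O–C9 as the only free hydroxyl and C6 as an acyl group that cannot be activated in the next step.

Step 11
Reactants: 15 hydroxy Weinreb amide
Product: 16 (2R,4S,5S,7R)-7-[(1R)-1-bromopropyl]-5-[(tert-butyldimethylsilyl)oxy]-4-chloro-N-methoxy-N-methyloxepane-2-carboxamide
Conditions: CCl4, P(n-Oct)3, toluene, rt → 60 °C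
Reagents that add atoms: carbon tetrachloride ClC(Cl)(Cl)Cl
Why: Appel chlorination with SN2 inversion at C9 puts chlorine on the face opposite O–C10, and because only O–C9 is free the regiochemistry of the trans-chlorohydrin is fixed; the amide and silyloxy groups lie on the leaving-group face and cannot participate.

Step 12
Reactants: 16 chloro Weinreb amide
Product: 17 (2R,4S,5S,7R)-7-[(1R)-1-bromopropyl]-5-[(tert-butyldimethylsilyl)oxy]-4-chlorooxepane-2-carbaldehyde
Conditions: DIBAL-H, THF, −78 °C; Rochelle salt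
Reagents that add atoms: none
Why: DIBAL-H reduction of a Weinreb amide stops at the aldehyde because of the stable chelated tetrahedral intermediate.

Step 13
Reactants: 17 aldehyde
Product: 18 (1S)-1-{(2R,4S,5S,7R)-7-[(1R)-1-bromopropyl]-5-[(tert-butyldimethylsilyl)oxy]-4-chlorooxepan-2-yl}but-3-en-1-ol
Conditions: (−)-Ipc2B(allyl) (from (+)-α-pinene), Et2O, −78 °C; then NaOH, H2O2, 0 °C
Reagents that add atoms: (−)-B-allyldiisopinocampheylborane C=CCB([C@@H]1C[C@@H]2C[C@H]([C@H]1C)C2(C)C)[C@@H]1C[C@@H]2C[C@H]([C@H]1C)C2(C)C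
Why: Brown allylboration is reagent-controlled, the (+)-α-pinene-derived borane adding allyl to the Si face through a chair transition state, which matches the Felkin–Anh preference of the aldehyde and should set (6S).

Step 14
Reactants: 18 homoallylic alcohol
Product: 19 tert-butyl({(2R,4S,5S,7R)-7-[(1R)-1-bromopropyl]-4-chloro-2-[(1R)-1-chlorobut-3-en-1-yl]oxepan-5-yl}oxy)dimethylsilane
Conditions: CCl4, P(n-Oct)3, toluene, 70 °C
Reagents that add atoms: carbon tetrachloride ClC(Cl)(Cl)Cl
Why: Appel chlorination under the hot trioctylphosphine conditions used for hindered carbinols beside a cyclic ether should invert C6 to the (6R)-chloride.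

Step 15
Reactants: 20 ethynyltri(propan-2-yl)silane; 21 vinyl bromide
Product: 22 (but-3-en-1-yn-1-yl)tri(propan-2-yl)silane
Conditions: Pd(PPh3)4 (cat.), CuI (cat.), Et2NH, THF, 0 °C → rt
Reagents that add atoms: none
Why: Sonogashira coupling of a terminal alkyne with a vinyl halide gives the conjugated enyne partner and forms no stereocentre.

Step 16
Reactants: 19 allyl dichloride; 22 silyl enyne
Product: 23 tert-butyl({(2R,4S,5S,7R)-7-[(1R)-1-bromopropyl]-4-chloro-2-[(1R,3Z)-1-chloro-6-(triisopropylsilyl)hex-3-en-5-yn-1-yl]oxepan-5-yl}oxy)dimethylsilane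
Conditions: 22 (excess), Grubbs second-generation catalyst, CH2Cl2, 40 °C
Reagents that add atoms: none
Why: Cross-metathesis of a terminal alkene with a silyl-capped conjugated enyne is known to favour the Z-enyne, so C1–C3 and the C3=C4 bond are attached in one step, the substrate holding no other alkene.

Step 17
Reactants: 23 bis-silyl compound
Product: 24 (2R,4S,5S,7R)-7-[(1R)-1-bromopropyl]-4-chloro-2-[(1R,3Z)-1-chlorohex-3-en-5-yn-1-yl]oxepan-5-ol
Conditions: TBAF, AcOH, THF, 0 °C → rt
Reagents that add atoms: none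
Why: Fluoride cleaves the Si–O and alkynyl C–Si bonds, while acetic acid buffering should keep the freed C10 oxygen from closing an epoxide onto C9 or eliminating a halide.

**Compound list**
1 | (S)-4-benzyl-1,3-oxazolidin-2-one | O=C1N[C@@H](Cc2ccccc2)CO1 | starting material
2 | diglycolyl chloride | O=C(Cl)COCC(=O)Cl | starting material
3 | 3,3'-(2,2'-oxydiacetyl)bis[(4S)-4-benzyl-1,3-oxazolidin-2-one] | O=C(COCC(=O)N1[C@@H](Cc2ccccc2)COC1=O)N1[C@@H](Cc2ccccc2)COC1=O | intermediate
4 | (Z)-1,4-dichlorobut-2-ene | ClC/C=C\CCl | starting material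
5 | (Z)-1,4-diiodobut-2-ene | IC/C=C\CI | intermediate
6 | (4S)-4-benzyl-3-[(2R,4Z)-2-{2-[(4S)-4-benzyl-2-oxo-1,3-oxazolidin-3-yl]-2-oxoethoxy}-6-iodohex-4-enoyl]-1,3-oxazolidin-2-one (present as its sodium enolate) | O=C([C@@H](C/C=C\CI)OCC(=O)N1[C@@H](Cc2ccccc2)COC1=O)N1[C@@H](Cc2ccccc2)COC1=O | intermediate
7 | 3,3'-{[(2R,7R)-2,3,6,7-tetrahydrooxepine-2,7-diyl]dicarbonyl}bis[(4S)-4-benzyl-1,3-oxazolidin-2-one] | O=C([C@H]1CC=CC[C@H](C(=O)N2[C@@H](Cc3ccccc3)COC2=O)O1)N1[C@@H](Cc2ccccc2)COC1=O | intermediate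
8 | 3,3'-{[(2R,4R,5S,7R)-4,5-dihydroxyoxepane-2,7-diyl]dicarbonyl}bis[(4S)-4-benzyl-1,3-oxazolidin-2-one] (4,5-cis-diol) | O=C([C@H]1C[C@@H](O)[C@@H](O)C[C@H](C(=O)N2[C@@H](Cc3ccccc3)COC2=O)O1)N1[C@@H](Cc2ccccc2)COC1=O | intermediate
9 | γ-lactone (C2 carbonyl to O-4) of (2R,4R,5S,7R)-7-{[(4S)-4-benzyl-2-oxo-1,3-oxazolidin-3-yl]carbonyl}-4,5-dihydroxyoxepane-2-carboxylic acid; 5-OH free, on the lactone face | O=C([C@H]1C[C@H](O)[C@H]2C[C@@H](O1)C(=O)O2)N1[C@@H](Cc2ccccc2)COC1=O | intermediate
10 | 5-O-TBS ether of 9 | O=C([C@H]1C[C@H](O[Si](C)(C)C(C)(C)C)[C@H]2C[C@@H](O1)C(=O)O2)N1[C@@H](Cc2ccccc2)COC1=O | intermediate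
11 | γ-lactone (C2 carbonyl to O-4) of (2R,4R,5S,7R)-5-(TBSO)-4-hydroxy-7-(hydroxymethyl)oxepane-2-carboxylic acid | OC[C@H]1C[C@H](O[Si](C)(C)C(C)(C)C)[C@H]2C[C@@H](O1)C(=O)O2 | intermediate
12 | γ-lactone (C2 carbonyl to O-4) of (2R,4R,5S,7R)-5-(TBSO)-7-formyl-4-hydroxyoxepane-2-carboxylic acid | O=C[C@H]1C[C@H](O[Si](C)(C)C(C)(C)C)[C@H]2C[C@@H](O1)C(=O)O2 | intermediate
13 | γ-lactone (C2 carbonyl to O-4) of (2R,4R,5S,7R)-5-(TBSO)-4-hydroxy-7-[(1S)-1-hydroxypropyl]oxepane-2-carboxylic acid | CC[C@H](O)[C@H]1C[C@H](O[Si](C)(C)C(C)(C)C)[C@H]2C[C@@H](O1)C(=O)O2 | intermediate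
14 | γ-lactone (C2 carbonyl to O-4) of (2R,4R,5S,7R)-7-[(1R)-1-bromopropyl]-5-(TBSO)-4-hydroxyoxepane-2-carboxylic acid | CC[C@@H](Br)[C@H]1C[C@H](O[Si](C)(C)C(C)(C)C)[C@H]2C[C@@H](O1)C(=O)O2 | intermediate
15 | (2R,4R,5S,7R)-7-[(1R)-1-bromopropyl]-5-[(tert-butyldimethylsilyl)oxy]-4-hydroxy-N-methoxy-N-methyloxepane-2-carboxamide | CC[C@@H](Br)[C@H]1C[C@H](O[Si](C)(C)C(C)(C)C)[C@H](O)C[C@@H](O1)C(=O)N(C)OC | intermediate
16 | (2R,4S,5S,7R)-7-[(1R)-1-bromopropyl]-5-[(tert-butyldimethylsilyl)oxy]-4-chloro-N-methoxy-N-methyloxepane-2-carboxamide | CC[C@@H](Br)[C@H]1C[C@H](O[Si](C)(C)C(C)(C)C)[C@@H](Cl)C[C@@H](O1)C(=O)N(C)OC | intermediate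
17 | (2R,4S,5S,7R)-7-[(1R)-1-bromopropyl]-5-[(tert-butyldimethylsilyl)oxy]-4-chlorooxepane-2-carbaldehyde | CC[C@@H](Br)[C@H]1C[C@H](O[Si](C)(C)C(C)(C)C)[C@@H](Cl)C[C@@H](O1)C=O | intermediate
18 | (1S)-1-{(2R,4S,5S,7R)-7-[(1R)-1-bromopropyl]-5-[(tert-butyldimethylsilyl)oxy]-4-chlorooxepan-2-yl}but-3-en-1-ol | CC[C@@H](Br)[C@H]1C[C@H](O[Si](C)(C)C(C)(C)C)[C@@H](Cl)C[C@@H](O1)[C@@H](O)CC=C | intermediate
19 | tert-butyl({(2R,4S,5S,7R)-7-[(1R)-1-bromopropyl]-4-chloro-2-[(1R)-1-chlorobut-3-en-1-yl]oxepan-5-yl}oxy)dimethylsilane | CC[C@@H](Br)[C@H]1C[C@H](O[Si](C)(C)C(C)(C)C)[C@@H](Cl)C[C@@H](O1)[C@H](Cl)CC=C | intermediate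
20 | ethynyltri(propan-2-yl)silane | C#C[Si](C(C)C)(C(C)C)C(C)C | starting material
21 | vinyl bromide | C=CBr | starting material
22 | (but-3-en-1-yn-1-yl)tri(propan-2-yl)silane | C=CC#C[Si](C(C)C)(C(C)C)C(C)C | intermediate
23 | tert-butyl({(2R,4S,5S,7R)-7-[(1R)-1-bromopropyl]-4-chloro-2-[(1R,3Z)-1-chloro-6-(triisopropylsilyl)hex-3-en-5-yn-1-yl]oxepan-5-yl}oxy)dimethylsilane | CC[C@@H](Br)[C@H]1C[C@H](O[Si](C)(C)C(C)(C)C)[C@@H](Cl)C[C@@H](O1)[C@H](Cl)C/C=C\C#C[Si](C(C)C)(C(C)C)C(C)C | intermediate
24 | (2R,4S,5S,7R)-7-[(1R)-1-bromopropyl]-4-chloro-2-[(1R,3Z)-1-chlorohex-3-en-5-yn-1-yl]oxepan-5-ol | C#C/C=C\C[C@@H](Cl)[C@H]1C[C@H](Cl)[C@@H](O)C[C@H]([C@H](Br)CC)O1 | target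

**Count and risks**
Total step count: 17. Longest linear sequence: 15 (steps 1, 3–14, 16, 17; steps 2 and 15 are side branches).

Steps most likely to fail:

1. Step 3 (Proposed new method). The ring closure may go astray by SN2' attack of the second enolate (five-membered ring), by intermolecular oligomerisation, or by Z→E isomerisation of the diiodide before it reacts. Fallback with known chemistry, setting out from 3: twofold Evans-type alkylation with allyl iodide (NaHMDS, THF, −78 → −45 °C) should give the bis-allyl bis-imide F1, and ring-closing metathesis of its two terminal alkenes (Grubbs second-generation catalyst, CH2Cl2, 40 °C) returns to 7.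

2. Step 11. Displacement at the ring carbon C9, flanked by the silyloxy-bearing C10, may be slow, so that E2 elimination or thermal relactonisation of the γ-hydroxy amide competes at 60 °C. Fallback, setting out from 15: activation and displacement are separated, the alcohol being converted at −30 °C (Tf2O, pyridine, CH2Cl2) into the C4 triflate F2, which is displaced with inversion by soluble chloride (Bu4NCl, toluene, −20 → 0 °C), returning to 16 without heating.

3. Step 16. The cross-metathesis may give poor Z/E selectivity or stall because the enyne ties up the ruthenium carbene. Fallback, setting out from 19: ozonolysis of the terminal alkene (O3, CH2Cl2, −78 °C; PPh3) should give the β-chloro aldehyde F3, used cold at once; Stork–Zhao olefination (Ph3P+CH2I I−, NaHMDS, HMPA/THF, −78 °C) gives the (Z)-vinyl iodide F4; Sonogashira coupling with 20 (Pd(PPh3)4, CuI, Et2NH) returns to 23.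

Further compounds
F1 | step 3 | 3,3'-[(2R,2'R)-2,2'-oxybis(pent-4-enoyl)]bis[(4S)-4-benzyl-1,3-oxazolidin-2-one] | O=C([C@@H](CC=C)O[C@H](CC=C)C(=O)N1[C@@H](Cc2ccccc2)COC1=O)N1[C@@H](Cc2ccccc2)COC1=O
F2 | step 11 | (2R,4R,5S,7R)-7-[(1R)-1-bromopropyl]-5-[(tert-butyldimethylsilyl)oxy]-2-[methoxy(methyl)carbamoyl]oxepan-4-yl trifluoromethanesulfonate | CC[C@@H](Br)[C@H]1C[C@H](O[Si](C)(C)C(C)(C)C)[C@H](OS(=O)(=O)C(F)(F)F)C[C@@H](O1)C(=O)N(C)OC
F3 | step 16 | (3R)-3-{(2R,4S,5S,7R)-7-[(1R)-1-bromopropyl]-5-[(tert-butyldimethylsilyl)oxy]-4-chlorooxepan-2-yl}-3-chloropropanal | CC[C@@H](Br)[C@H]1C[C@H](O[Si](C)(C)C(C)(C)C)[C@@H](Cl)C[C@@H](O1)[C@H](Cl)CC=O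
F4 | step 16 | tert-butyl({(2R,4S,5S,7R)-7-[(1R)-1-bromopropyl]-4-chloro-2-[(1R,3Z)-1-chloro-4-iodobut-3-en-1-yl]oxepan-5-yl}oxy)dimethylsilane | CC[C@@H](Br)[C@H]1C[C@H](O[Si](C)(C)C(C)(C)C)[C@@H](Cl)C[C@@H](O1)[C@H](Cl)C/C=C\I
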